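The cyclohexene ring (C3a–C4–C5–C6=C7–C7a, indene numbering of the target) is a Diels–Alder retron: its C6=C7 alkene lies between the C4–C5 bond (two adjacent quaternary carbons) and the C3a–C7a ring-fusion bond. One intramolecular [4+2] cycloaddition of an acyclic all-E hydroxy tetraenal closes both bonds, both rings and four stereocentres, with the cyclopentanone carbons C1–C3 as tether. The two pseudo-C2-related methyl stereocentres of that tether come from one enantiopure propargylic mesylate used twice (allenylzinc, then allenylindium addition). Each resulting ethyl alkyne becomes an (E)-2-ethyl enal by hydrozirconation–carbonylation.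

Key step: step 10

Remark on the chemistry: hex-3-yn-2-one, paraformaldehyde, 2-(triphenylphosphoranylidene)butanal and diethyl benzylphosphonate are taken as commercial; the carbinol configuration at the future C2 has no bearing on the target because C2 ends as the ketone.

Step 1
Reactants: 1 hex-3-yn-2-one
Product: 2 (S)-hex-3-yn-2-ol
Conditions: Ru[(S,S)-TsNCH(Ph)CH(Ph)NH](p-cymene) (0.5 mol %), i-PrOH, rt
Reagents that add atoms: none
Why: Noyori asymmetric transfer hydrogenation of an alkynyl methyl ketone; the (S,S)-catalyst is expected to deliver hydride to the face that gives the (S)-propargylic alcohol, with 2-propanol as hydrogen donor.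

Step 2
Reactants: 2 (S)-hex-3-yn-2-ol
Product: 3 (S)-hex-3-yn-2-yl methanesulfonate
Conditions: MsCl, Et3N, CH2Cl2, −78 °C
Reagents that add atoms: methanesulfonyl chloride, CS(=O)(=O)Cl
Why: O-sulfonylation of a secondary alcohol; no bond to the stereocentre is broken, so the S configuration should be retained and the leaving group for the SN2' metalation is in place.

Step 3
Reactants: 3 (S)-hex-3-yn-2-yl methanesulfonate; 4 formaldehyde
Product: 6 (R)-2-methylhex-3-yn-1-ol, via allenylzinc 5 (not isolated)
Conditions: Pd(OAc)2 (5 mol %), PPh3 (5 mol %), Et2Zn (3 equiv), THF, −78 → −20 °C; CH2O (monomer from cracked paraformaldehyde, THF solution); aq NH4Cl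
Reagents that add atoms: none
Why: Marshall propargylation: zerovalent palladium formed in the flask should displace the mesylate anti-SN2', transmetalation gives the configurationally defined allenylzinc 5, and its cyclic SE2' addition to formaldehyde regenerates the alkyne with net inversion at the former carbinol carbon, which sets the R methyl stereocentre (C1 of the target).

Step 4
Reactants: 6 (R)-2-methylhex-3-yn-1-ol
Product: 9 (2E,4R)-2-ethyl-5-hydroxy-4-methylpent-2-enal, via alkenylzirconocene 7 (not isolated), via acylzirconocene 8 (not isolated)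
Conditions: Cp2Zr(H)Cl (2.3 equiv), THF, rt; CO (1 atm), rt; 1 M HCl, 0 °C
Reagents that add atoms: carbon monoxide, [C-]#[O+]
Why: Schwartz hydrozirconation–carbonylation: after zirconation of the hydroxyl, syn addition of Zr–H should place zirconium on the less hindered, ethyl-bearing alkyne carbon, CO inserts with retention and protonolysis releases the enal, whose E geometry follows from the syn addition.

Step 5
Reactants: 9 (2E,4R)-2-ethyl-5-hydroxy-4-methylpent-2-enal; 10 2-(triphenylphosphoranylidene)butanal
Product: 11 (2E,4E,6R)-2,4-diethyl-7-hydroxy-6-methylhepta-2,4-dienal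
Conditions: 10 (1.2 equiv), toluene, 90 °C
Reagents that add atoms: none
Why: Wittig olefination with a formyl-stabilised ylide, which should give the E trisubstituted alkene and stop largely at the dienal because the product is the less electrophilic aldehyde; the stereocentre is not involved.

Step 6
Reactants: 11 (2E,4E,6R)-2,4-diethyl-7-hydroxy-6-methylhepta-2,4-dienal; 12 diethyl benzylphosphonate
Product: 13 (2R,3E,5E,7E)-4,6-diethyl-2-methyl-8-phenylocta-3,5,7-trien-1-ol
Conditions: 12 (2.3 equiv), n-BuLi (2.2 equiv), THF, −78 → 0 °C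
Reagents that add atoms: none
Why: Horner–Wadsworth–Emmons olefination with a benzylic phosphonate anion (one equivalent is consumed by the hydroxyl), expected to give the conjugated (E)-styryl alkene.

Step 7
Reactants: 13 (2R,3E,5E,7E)-4,6-diethyl-2-methyl-8-phenylocta-3,5,7-trien-1-ol
Product: 14 (2R,3E,5E,7E)-4,6-diethyl-2-methyl-8-phenylocta-3,5,7-trienal
Conditions: Dess–Martin periodinane, NaHCO3, CH2Cl2, 0 °C; crude aldehyde used at once
Reagents that add atoms: none
Why: Dess–Martin oxidation under buffered, non-basic conditions, chosen because the α-stereocentre of this β,γ-unsaturated aldehyde is prone to enolisation.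

Step 8
Reactants: 14 (2R,3E,5E,7E)-4,6-diethyl-2-methyl-8-phenylocta-3,5,7-trienal; 3 (S)-hex-3-yn-2-yl methanesulfonate
Product: 16 (5R,6S,7R,8E,10E,12E)-9,11-diethyl-5,7-dimethyl-13-phenyltrideca-8,10,12-trien-3-yn-6-ol, via allenylindium 15 (not isolated)
Conditions: 3 (1.5 equiv), Pd(dppf)Cl2 (5 mol %), InI (1.6 equiv), THF–HMPA (3:1), 0 °C → rt; aq NH4Cl
Reagents that add atoms: none
Why: Marshall propargylation in its Barbier-type indium variant: zerovalent palladium formed in the flask should displace the mesylate anti-SN2', oxidative transmetalation with indium monoiodide gives the configurationally defined allenylindium 15 with no basic dialkylzinc in contact with the enolisable aldehyde, and its cyclic SE2' addition should fix the new methyl stereocentre (C3 of the target) as R by chirality transfer and give the anti carbinol in what is expected to be the Felkin-matched pairing.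

Step 9
Reactants: 16 (5R,6S,7R,8E,10E,12E)-9,11-diethyl-5,7-dimethyl-13-phenyltrideca-8,10,12-trien-3-yn-6-ol
Product: 19 (2E,4R,5S,6R,7E,9E,11E)-2,8,10-triethyl-5-hydroxy-4,6-dimethyl-12-phenyldodeca-2,7,9,11-tetraenal, via alkenylzirconocene 17 (not isolated), via acylzirconocene 18 (not isolated)
Conditions: Cp2Zr(H)Cl (2.2 equiv), THF, rt, short contact; CO (1 atm); 1 M HCl, 0 °C
Reagents that add atoms: carbon monoxide, [C-]#[O+]
Why: Schwartz hydrozirconation–carbonylation: the internal alkyne should react far faster than the di- and trisubstituted alkenes of the triene, zirconium again going to the ethyl-bearing carbon, so that CO insertion and protonolysis give the (E)-2-ethyl enal that serves as dienophile.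

Step 10
Reactants: 19 (2E,4R,5S,6R,7E,9E,11E)-2,8,10-triethyl-5-hydroxy-4,6-dimethyl-12-phenyldodeca-2,7,9,11-tetraenal
Product: 20 (1R,2S,3R,3aS,4S,5R,7aS)-4,5,7-triethyl-2-hydroxy-1,3-dimethyl-5-[(E)-2-phenylethenyl]-2,3,3a,4,5,7a-hexahydro-1H-indene-4-carbaldehyde
Conditions: toluene (0.01 M), BHT (cat.), 90 °C
Reagents that add atoms: none
Why: A thermal, concerted but asynchronous intramolecular Diels–Alder reaction of the terminally tethered (type 1) class, closest to cycloadditions of 1,6,8-nonatrienes with an (E)-activated dienophile: diene C7=C8–C9=C10 and enal C2=C3 of 19 should combine suprafacially to form C3–C7 and C2–C10 (C3a–C7a and C4–C5 of 20). The six-membered ring closes as the [4+2] ring and the five-membered ring closes at the same time through the three-carbon tether C4–C6 onto the shared ring-fusion bond, the styryl diene C9–C12 being out of reach because it would need a seven-membered tether ring. The quaternary centres C4 and C5 of 20 follow stereospecifically from the E geometry of the enal (ethyl cis to the tether) and of the 9,10-alkene (styryl outside), and their relation to the ring fusion from the formyl-endo transition state, which gives the trans-fused hydrindane and keeps the α-ethyl group exo. The absolute sense at C3a and C7a is set by the two methyl-bearing tether stereocentres: each turns its hydrogen into the plane of the adjacent alkene, eclipsing the cis ethyl group to avoid A(1,3) strain, so both methyl groups are pseudo-equatorial on the forming cyclopentane only on the diene face that leads to 20, and the two controls reinforce each other because the centres are pseudo-C2-related. The step thus needs peri-, endo/exo and π-facial selectivity, secured by tether length, by the exo preference of the dienophile α-substituent and by the matched allylic-strain control; the hydroxyl ends trans to the C4 substituent on the cyclopentane and cannot close a lactol.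

Step 11
Reactants: 20 (1R,2S,3R,3aS,4S,5R,7aS)-4,5,7-triethyl-2-hydroxy-1,3-dimethyl-5-[(E)-2-phenylethenyl]-2,3,3a,4,5,7a-hexahydro-1H-indene-4-carbaldehyde
Product: 21 norspiculoic acid A
Conditions: CrO3, H2SO4, H2O, acetone, 0 °C
Reagents that add atoms: water, O
Why: Jones oxidation should convert the secondary alcohol to the cyclopentanone and, through its hydrate, the neopentyl aldehyde to the carboxylic acid in one operation; both α-methyl groups sit trans to their ring-fusion neighbours, the thermodynamically preferred arrangement, so acid should not scramble them.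

**Compound list**

1 | hex-3-yn-2-one | CCC#CC(C)=O | starting material
2 | (S)-hex-3-yn-2-ol | C[C@H](O)C#CCC | intermediate
3 | (S)-hex-3-yn-2-yl methanesulfonate | C[C@H](OS(C)(=O)=O)C#CCC | intermediate
4 | formaldehyde (monomer from paraformaldehyde) | C=O | starting material
5 | ethyl[(aR)-hexa-2,3-dien-4-yl]zinc (allenylzinc, not isolated) | CC[Zn]C(CC)=[C@@]=C(C)[H] | intermediate
6 | (R)-2-methylhex-3-yn-1-ol | OC[C@H](C)C#CCC | intermediate
7 | alkenylzirconocene from 6: Cp2Zr(Cl) alkoxide at O, Cp2Zr(Cl) on the ethyl-bearing alkene carbon, Zr and H cis (Cp written σ-bonded, not isolated) | C[C@@H](CO[Zr](Cl)(C1C=CC=C1)C1C=CC=C1)/C=C(\CC)[Zr](Cl)(C1C=CC=C1)C1C=CC=C1 | intermediate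
8 | acylzirconocene from 7 after CO insertion (not isolated) | C[C@@H](CO[Zr](Cl)(C1C=CC=C1)C1C=CC=C1)/C=C(\CC)C(=O)[Zr](Cl)(C1C=CC=C1)C1C=CC=C1 | intermediate
9 | (2E,4R)-2-ethyl-5-hydroxy-4-methylpent-2-enal | C[C@@H](CO)/C=C(\CC)C=O | intermediate
10 | 2-(triphenylphosphoranylidene)butanal | CCC(C=O)=P(c1ccccc1)(c1ccccc1)c1ccccc1 | starting material
11 | (2E,4E,6R)-2,4-diethyl-7-hydroxy-6-methylhepta-2,4-dienal | C[C@@H](CO)/C=C(CC)/C=C(\CC)C=O | intermediate
12 | diethyl benzylphosphonate | CCOP(=O)(Cc1ccccc1)OCC | starting material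
13 | (2R,3E,5E,7E)-4,6-diethyl-2-methyl-8-phenylocta-3,5,7-trien-1-ol | C[C@@H](CO)/C=C(CC)/C=C(CC)/C=C/c1ccccc1 | intermediate
14 | (2R,3E,5E,7E)-4,6-diethyl-2-methyl-8-phenylocta-3,5,7-trienal | C[C@@H](C=O)/C=C(CC)/C=C(CC)/C=C/c1ccccc1 | intermediate
15 | [(aR)-hexa-2,3-dien-4-yl](iodo)(methanesulfonato)indium (allenylindium, not isolated) | CS(=O)(=O)O[In](I)C(CC)=[C@@]=C(C)[H] | intermediate
16 | (5R,6S,7R,8E,10E,12E)-9,11-diethyl-5,7-dimethyl-13-phenyltrideca-8,10,12-trien-3-yn-6-ol | c1ccccc1/C=C/C(CC)=C/C(CC)=C/[C@@H](C)[C@H](O)[C@H](C)C#CCC | intermediate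
17 | alkenylzirconocene from 16: Cp2Zr(Cl) alkoxide at O, Cp2Zr(Cl) on the ethyl-bearing alkene carbon (Cp written σ-bonded, not isolated) | c1ccccc1/C=C/C(CC)=C/C(CC)=C/[C@@H](C)[C@H](O[Zr](Cl)(C1C=CC=C1)C1C=CC=C1)[C@H](C)/C=C(\CC)[Zr](Cl)(C1C=CC=C1)C1C=CC=C1 | intermediate
18 | acylzirconocene from 17 after CO insertion (not isolated) | c1ccccc1/C=C/C(CC)=C/C(CC)=C/[C@@H](C)[C@H](O[Zr](Cl)(C1C=CC=C1)C1C=CC=C1)[C@H](C)/C=C(\CC)C(=O)[Zr](Cl)(C1C=CC=C1)C1C=CC=C1 | intermediate
19 | (2E,4R,5S,6R,7E,9E,11E)-2,8,10-triethyl-5-hydroxy-4,6-dimethyl-12-phenyldodeca-2,7,9,11-tetraenal | c1ccccc1/C=C/C(CC)=C/C(CC)=C/[C@@H](C)[C@H](O)[C@H](C)/C=C(\CC)C=O | intermediate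
20 | (1R,2S,3R,3aS,4S,5R,7aS)-4,5,7-triethyl-2-hydroxy-1,3-dimethyl-5-[(E)-2-phenylethenyl]-2,3,3a,4,5,7a-hexahydro-1H-indene-4-carbaldehyde | CCC1=C[C@](/C=C/c2ccccc2)(CC)[C@@](CC)(C=O)[C@H]2[C@H]1[C@@H](C)[C@H](O)[C@@H]2C | intermediate
21 | norspiculoic acid A, (1R,3R,3aS,4S,5R,7aS)-4,5,7-triethyl-1,3-dimethyl-2-oxo-5-[(E)-2-phenylethenyl]-2,3,3a,4,5,7a-hexahydro-1H-indene-4-carboxylic acid | CCC1=C[C@](/C=C/c2ccccc2)(CC)[C@@](CC)(C(=O)O)[C@H]2[C@H]1[C@@H](C)C(=O)[C@@H]2C | target

**Step count and risks**

Total step count: 11. Longest linear sequence: 11 steps (1 → 21; mesylate 3 is used a second time in step 8).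

Steps most likely to fail:

Step 8. Aldehyde 14 may enolise toward the triene during oxidation, handling or the indium-mediated addition, which would epimerise its α-carbon or move the 3,4-alkene into conjugation and so erode the C1 methyl stereocentre of the target. The fallback reverses the order, so that the propargylation is run on a saturated β-silyloxy aldehyde and the triene is grown afterwards. It sets out from mesylate 3 and comes back at 16. Commercial methyl (R)-3-hydroxy-2-methylpropanoate would be silylated (TBSCl, imidazole) to methyl (R)-3-[(tert-butyldimethylsilyl)oxy]-2-methylpropanoate F1 and reduced (i-Bu2AlH, −78 °C) to (R)-3-[(tert-butyldimethylsilyl)oxy]-2-methylpropanal F2. Addition of allenylzinc 5, generated from 3 as in step 3, should give the syn,anti stereotriad (2R,3R,4R)-1-[(tert-butyldimethylsilyl)oxy]-2,4-dimethyloct-5-yn-3-ol F3, and TBAF should give (2R,3R,4R)-2,4-dimethyloct-5-yne-1,3-diol F4. Selective oxidation of the primary alcohol (TEMPO, PhI(OAc)2) to (2S,3R,4R)-3-hydroxy-2,4-dimethyloct-5-ynal F5, followed in the same flask by Wittig reaction with 10, should give (2E,4R,5S,6R)-2-ethyl-5-hydroxy-4,6-dimethyldec-2-en-7-ynal F6. A second Wittig reaction with 10 should give (2E,4E,6R,7S,8R)-2,4-diethyl-7-hydroxy-6,8-dimethyldodeca-2,4-dien-9-ynal F7, and Horner–Wadsworth–Emmons reaction with the anion of 12 should then give 16.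

Step 9. Cp2Zr(H)Cl may add to the conjugated triene or to the wrong alkyne carbon, and material may be lost on acidic protonolysis. The fallback replaces the early-metal hydride by a late-metal one that leaves alkenes alone and brings in the formyl carbon by a separate step. It sets out from 16 and comes back at 19. Syn-hydrostannation (Bu3SnH, Pd(PPh3)2Cl2 cat., THF, 0 °C) should give tributyl[(3E,5R,6S,7R,8E,10E,12E)-9,11-diethyl-6-hydroxy-5,7-dimethyl-13-phenyltrideca-3,8,10,12-tetraen-3-yl]stannane F8. Iododestannylation (I2, CH2Cl2, 0 °C) should give (3E,5R,6S,7R,8E,10E,12E)-9,11-diethyl-3-iodo-5,7-dimethyl-13-phenyltrideca-3,8,10,12-tetraen-6-ol F9. Iodine–lithium exchange (t-BuLi, 3 equiv, −78 °C) and formylation with DMF should give 19.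

Step 3. Capture of allenylzinc 5 by monomeric formaldehyde may be slow or incomplete (repolymerisation of the electrophile, competing ethyl transfer from Et2Zn), and 5 may partly racemise while it waits. The fallback takes the first methyl stereocentre from the chiral pool and makes the enal by olefination, by-passing steps 3 and 4. It sets out from ylide 10 and comes back at 9. Commercial methyl (S)-3-hydroxy-2-methylpropanoate would be silylated to methyl (S)-3-[(tert-butyldimethylsilyl)oxy]-2-methylpropanoate F10 and reduced (i-Bu2AlH, −78 °C) to (S)-3-[(tert-butyldimethylsilyl)oxy]-2-methylpropanal F11. Wittig reaction with 10 (toluene, 80 °C) should give (2E,4R)-5-[(tert-butyldimethylsilyl)oxy]-2-ethyl-4-methylpent-2-enal F12, and desilylation (HF·pyridine, THF) should give 9.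

Further compounds
F1 | step 8 | methyl (R)-3-[(tert-butyldimethylsilyl)oxy]-2-methylpropanoate | COC(=O)[C@H](C)CO[Si](C)(C)C(C)(C)C
F2 | step 8 | (R)-3-[(tert-butyldimethylsilyl)oxy]-2-methylpropanal | O=C[C@H](C)CO[Si](C)(C)C(C)(C)C
F3 | step 8 | (2R,3R,4R)-1-[(tert-butyldimethylsilyl)oxy]-2,4-dimethyloct-5-yn-3-ol | CC(C)(C)[Si](C)(C)OC[C@@H](C)[C@H](O)[C@H](C)C#CCC
F4 | step 8 | (2R,3R,4R)-2,4-dimethyloct-5-yne-1,3-diol | OC[C@@H](C)[C@H](O)[C@H](C)C#CCC
F5 | step 8 | (2S,3R,4R)-3-hydroxy-2,4-dimethyloct-5-ynal | O=C[C@@H](C)[C@H](O)[C@H](C)C#CCC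
F6 | step 8 | (2E,4R,5S,6R)-2-ethyl-5-hydroxy-4,6-dimethyldec-2-en-7-ynal | O=C/C(CC)=C/[C@@H](C)[C@H](O)[C@H](C)C#CCC
F7 | step 8 | (2E,4E,6R,7S,8R)-2,4-diethyl-7-hydroxy-6,8-dimethyldodeca-2,4-dien-9-ynal | O=C/C(CC)=C/C(CC)=C/[C@@H](C)[C@H](O)[C@H](C)C#CCC
F8 | step 9 | tributyl[(3E,5R,6S,7R,8E,10E,12E)-9,11-diethyl-6-hydroxy-5,7-dimethyl-13-phenyltrideca-3,8,10,12-tetraen-3-yl]stannane | c1ccccc1/C=C/C(CC)=C/C(CC)=C/[C@@H](C)[C@H](O)[C@H](C)/C=C(\CC)[Sn](CCCC)(CCCC)CCCC
F9 | step 9 | (3E,5R,6S,7R,8E,10E,12E)-9,11-diethyl-3-iodo-5,7-dimethyl-13-phenyltrideca-3,8,10,12-tetraen-6-ol | c1ccccc1/C=C/C(CC)=C/C(CC)=C/[C@@H](C)[C@H](O)[C@H](C)/C=C(\CC)I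
F10 | step 3 | methyl (S)-3-[(tert-butyldimethylsilyl)oxy]-2-methylpropanoate | COC(=O)[C@@H](C)CO[Si](C)(C)C(C)(C)C
F11 | step 3 | (S)-3-[(tert-butyldimethylsilyl)oxy]-2-methylpropanal | O=C[C@@H](C)CO[Si](C)(C)C(C)(C)C
F12 | step 3 | (2E,4R)-5-[(tert-butyldimethylsilyl)oxy]-2-ethyl-4-methylpent-2-enal | C[C@@H](CO[Si](C)(C)C(C)(C)C)/C=C(\CC)C=O
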